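Readings and results are simulated from invented constants, and the scatter is random.

- Target first: set it against whatever else has left the starting material, and read that split early.

| flask | starting material | partner | second substrate | protic impurity | temperature | remark | time |
|---|---|---|---|---|---|---|---|
| summer | 0.62 M | 0.64 equiv | 2 equiv | 0.062 M | 0 °C | run made earlier |  |
| autumn | 0.62 M | 0.81 equiv | 2 equiv | 0.062 M | 20 °C | run made earlier |  |
| epsilon | 0.62 M | 1.20 equiv | 2.00 equiv | 0.0620 M |  | at 5 °C throughout | 10 min |
| eta | 0.62 M | 0.800 equiv | 2.00 equiv | 0.0620 M |  | at 5 °C until 2.0 min, from then on at 35 °C | 10 min |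

| run | time / min | target / % | starting material / % |
|---|---|---|---|
| summer | 0.667 | 3 | 89 |
| summer | 2.00 | 16 | 66 |
| summer | 4.00 | 24 | 48 |
| summer | 5.00 | 25 | 43 |
| summer | 8.00 | 30 | 25 |
| summer | 10.0 | 33 | 18 |
| autumn | 0.333 | 23 | 51 |
| autumn | 1.00 | 35 | 26 |
| autumn | 2.00 | 45 | 21 |
| autumn | 2.50 | 42 | 13 |
| autumn | 4.00 | 48 | 8 |
| autumn | 5.00 | 43 | 3 |

(standard deviation of a reading: 2 percentage points)

* which of the two ends with the higher amount of target, in percent of the starting material charged ("neither" if they lie within 2 percentage points) (epsilon / eta / neither)
* target at the end, in percent of the starting material charged, epsilon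
* target at the end, in percent of the starting material charged, eta



- Divide target by the other losses, then by partner per second substrate charged. Summer at 2.00 min reads 2.78, and autumn at 0.333 min reads 2.18. With this scatter, treat them as one reading across 0 °C and 20 °C.
- Carry their mean, 2.48, as the selectivity factor: target made per other loss, for each partner per second substrate.
- Reckon a high version: partner stays at its charge and the starting material is used up. Target is then 59.8% in epsilon and 49.8% in eta.
- Reckon a low version: partner sits from the start at what the high version leaves. Eta gives 27.2%. Epsilon, also stopped at the 82.0% of starting material that summer had used by its reading at 10.0 min, gives 35.1%.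
- Partner falls as target forms, so expect each flask between its two versions. Autumn has 0.81 equiv of partner against 0.800 equiv in eta, and its last two readings average 45.5%, which stands 0.809 of the way from the low to the high version of eta.
- Put epsilon at that same place: 55.1%, more than the 45.5% expected of eta.
- The forecast chooses the other order: eta higher, epsilon 31% (22% to 44%), eta 41% (33% to 48%), holding for epsilon that “abundant live partner erodes target”.
- The flasks give epsilon as the higher: epsilon 54.8%, eta 44.9%.

    starting material + target → side product (k = 0.119 M⁻¹ min⁻¹, Ea = 70.0 kJ mol⁻¹)
    second substrate + protic impurity → quenched substrate (k = 2.59 M⁻¹ min⁻¹, Ea = 48.0 kJ mol⁻¹)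
    second substrate + partner → second product (k = 0.0281 M⁻¹ min⁻¹, Ea = 66.0 kJ mol⁻¹)
    starting material + partner → target (k = 0.552 M⁻¹ min⁻¹, Ea = 68.0 kJ mol⁻¹)
    starting material ⇌ dormant form (K = 3.10, k = 0.109 min⁻¹, Ea = 88.0 kJ mol⁻¹, ΔH = −85.0 kJ mol⁻¹)
    starting material + second substrate → cross product (k = 0.0487 M⁻¹ min⁻¹, Ea = 72.0 kJ mol⁻¹)
    (constants at 5 °C)

- Epsilon stands 0.798 of the way from low to high, and eta 0.783, against the 0.809 from autumn. Now take the neighbour, eta with 1.40 equiv of partner instead of 0.800 equiv. The same factor gives a high version of 63.5% and a low one of 48.7%, and the autumn place gives 60.7%. The neighbour ends with 15.0% cross product, 17.3% side product and 67.7% target, more than the high version of 63.5%.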